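Remark: 4-bromo-2,6-dimethoxyphenol (4) is assumed to be purchasable; the chiral intermediates 7, 8, 10 and 12 are racemic and drawn as one enantiomer, which is immaterial because 3, 11, 14 and the target are meso.

## Structural features

The target is a single oxolane ring carrying two 4-hydroxy-3,5-dimethoxyphenyl rings on C2 and C5 (aryl–C bonds) and two hydroxymethyl groups on C3 and C4. All four ring carbons are stereocentres and all four substituents lie on one face; a mirror plane through O1 and the midpoint of C3–C4 makes the compound meso, (2R,3R,4S,5S), so only relative configuration has to be controlled. This all-cis arrangement is the most crowded diastereomer, so it has to be reached under kinetic control and then shielded from equilibration. The fragile points are the benzylic C2–O1 and C5–O1 bonds (they ionise under acid with para-oxygen assistance and can hydrogenolyse), the oxidisable electron-rich phenols, and any stage at which C3 or C4 is α to a carbonyl group. The difficulty is therefore not the connectivity but forcing two aryl groups onto the face already occupied by two one-carbon arms. The feature exploited is that the CH2OH carbons on C3 and C4 are vicinal and cis: they can be tied together as the two sp2 carbons of a cyclobutene fused across C3–C4, while O1 and C2–C5 correspond atom for atom to the ring of maleic anhydride. The fused four-membered ring then gives the oxolane a convex and a concave face, which the later hydride deliveries use.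

## Logic of the disconnections

15 ⇒ 14. The two phenolic O–CH2Ph bonds are added back. Free phenols would quench 6 and 9 and would be attacked by ozone, so one robust protecting group is carried throughout. Nothing is gained in skeleton, but every earlier step becomes feasible. The forward step must remove both benzyl groups without cleaving the two benzylic C–O bonds of the oxolane, hence neutral hydrogenolysis stopped after the theoretical uptake.

14 ⇒ 11 (through 13 and 12). The two hydroxymethyl carbons are reconnected by a C=C bond, so both primary alcohols trace back to one alkene. These carbons sit cis on neighbouring ring atoms; joined, they turn the C3/C4 relationship into a ring fusion that cannot epimerise and give the oxolane two distinct faces. The gain is the loss of two free hydroxyl groups and of two configurational degrees of freedom. The forward step must cleave a strained alkene in the presence of two trialkoxyarenes and reduce 13 faster than it enolises.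

11 ⇒ 10 ⇒ 8 + 9. First the benzylic C–H bond at the second aryl-bearing carbon is cut (hydride removed, hydroxyl added), then the aryl–C bond. A hemiketal carbon is chosen because its oxocarbenium ion is planar, so configuration is decided only by the face from which hydride arrives. The gain is that the second aryl ring enters as a plain aryl nucleophile onto a carbonyl group. The demand is exo delivery of hydride, which places the aryl group on the concave face beside the cyclobutene, and a product that is not left in contact with acid.

8 ⇒ 7 ⇒ 3 + 6. The same cuts are made at the other aryl-bearing carbon: the benzylic C–H bond together with the ring C–O bond of the lactone, then the aryl–C(=O) bond. Because 3 is meso, either carbonyl may be attacked, so no regiochemical question arises. The first aryl group thus costs one addition. The demands are mono-addition of 6 and hydride capture of the acyloxy-substituted cation on its exo face before the benzylic C–O bond of 8 can ionise again.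

6 and 9 ⇒ 5 ⇒ 4. The carbon–metal bonds and the benzyl–oxygen bond are cut, so that one bromide supplies both aryl rings. This uses the symmetry of the target: one building block, two organometallic modes. The forward steps only require that the benzyl ether tolerates magnesium insertion and bromine–lithium exchange.

3 ⇒ 1 + 2. The two C–C bonds joining the ring-fusion carbons to the alkene carbons are cut, a retro-[2+2]. This is the greatest simplification: all five ring atoms of the oxolane come from 1, both hydroxymethyl carbons from 2, and the C3/C4 stereocentres from the impossibility of a trans fusion. The forward step must favour cross-addition over photodimerisation of 1 and over a second addition to 3.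

## Other disconnections considered

Alternative 1: The cut runs through O1–C5 and C2–C3 of the oxolane, a [3+2] dissection into the trans-configured donor–acceptor cyclopropane A1 and the aldehyde A2.
- Forward key step: Sn(OTf)2 would activate the geminal diester of A1. The carbonyl oxygen of A2 would displace the malonate carbon at the benzylic carbon with inversion, and the malonate would close onto the resulting oxocarbenium ion to give A3 with the 2,5-cis and 4,5-cis relationships.
- In its favour: the ring and three of the four stereocentres arise in one catalytic, convergent step, and no organometallic aryl reagent is needed. It also needs no photochemistry, acetylene or ozone, so on operational safety it is the better plan.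
- Against it here: C3 of A3 is quaternary, so one ester must be removed and the survivor must end cis to both neighbours. That is the less stable orientation of a centre α to a carbonyl group, and it is freely epimerisable under hot dealkoxycarbonylation conditions. The chosen plan keeps exactly this centre locked in a ring fusion. The strongly donating aryl group also makes A1 prone to ring opening and cis–trans scrambling through the benzylic zwitterion, and two different phenol protecting groups are needed.
- Comparison: on mechanism the two plans are equal in how well the 2,5-cis relationship is founded (envelope transition state there, convex-face hydride here). On step count they are about equal, since A1 needs roughly three steps before annulation, dealkoxycarbonylation, reduction and debenzylation. The alternative places its stereochemical weak point at the end.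

Alternative 2: Both aryl–C bonds (at C2 and C5) are cut, leaving the preformed cis-3,4-disubstituted oxolane A4, whose quinolin-8-yl amides act as directing groups, and the aryl iodide A5.
- Forward key step: a double amide-directed C(sp3)–H arylation with Pd(OAc)2 and AgOAc. Each amide chelates divalent palladium, a five-membered palladacycle forms at the cis C–H bond of the neighbouring O–CH2 group, and coupling with A5 gives A6 all-cis.
- In its favour: it is the most direct construction. The cis relationship of aryl to carbonyl is imposed by the palladacycle much as the bicycle imposes it in the chosen plan, so the stereochemical logic is equal. Up to A6 it is clearly better on step count, and it avoids photochemistry and ozone.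
- Against it here: the C–H bonds to be cleaved are α to the ring oxygen and flanked by a second bulky amide, and the second arylation must proceed on an already crowded ring. Stoichiometric silver is consumed. Two robust secondary amides must then be turned into CH2OH groups through activated carbonyl derivatives, in which C3 and C4 are acidic while sitting in the least stable arrangement; loss of configuration by enolisation is the expected weak point.
- Comparison: the alternative is shorter (about six steps), which is a point in its favour. It concentrates its risk in a crowded double C–H functionalisation and an epimerisation-prone endgame. The chosen plan exposes C3 and C4 to enolisation only in the short-lived 13.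

Alternative 3: The cut is the C3–C4 bond, regenerated as a C3=C4 double bond by extrusion of SO2 from the six-membered sulfone A7. In A7 the ester-bearing carbons flank sulfur and the aryl-bearing carbons flank oxygen.
- Forward key step: CBr2F2 would halogenate an α-sulfonyl carbon of A7, KOH on Al2O3 would induce 1,3-elimination to an episulfone, and loss of SO2 would contract the ring to A8 (Ramberg–Bäcklund reaction). The 2,5-cis relationship is carried over from the diequatorial 2,6-diaryl arrangement of A7.
- In its favour: the 2,6-cis geometry of A7 is the thermodynamically preferred one, so the aryl relationship needs no kinetic control; on that point it is better founded than the chosen plan. The design is two-directional. Hydrogenation of A8 from the face remote from both aryl groups would set C3 and C4 together, all-cis, possibly with simultaneous debenzylation, which would save a step.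
- Against it here: the protons at C2 and C5 of A8 are at once benzylic, allylic, α to oxygen and γ to an unsaturated ester, so the basic ring-contraction conditions invite double-bond migration or loss of the cis relationship. The tetrasubstituted, electron-poor alkene should be slow to hydrogenate, and its allylic–benzylic C–O bonds are candidates for hydrogenolysis under those same conditions. Access to A7 as one diastereomer also takes several steps.
- Comparison: face-selective hydrogenation is the mechanistic equal of convex-face hydride delivery, and the step counts are about equal. On the stability of intermediates the chosen plan is better, because its crowded centres are created late and under non-basic conditions.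

Key step: step 1

## Route

Step 1
Reactants: 1 maleic anhydride; 2 acetylene
Product: 3 cis-3-oxabicyclo[3.2.0]hept-6-ene-2,4-dione (cis-cyclobut-3-ene-1,2-dicarboxylic anhydride; meso)
Conditions: HC≡CH (1 atm, continuous stream, excess), Ph2CO (10 mol%), EtOAc, hν (medium-pressure Hg lamp, Pyrex, λ > 300 nm), −30 °C
Reagents that add atoms: none
Why: Benzophenone absorbs through Pyrex and passes its triplet energy to 1; triplet 1 adds to 2 to give a triplet 1,4-biradical (α-acyl radical on the anhydride ring, vinyl radical on the former alkyne), which after intersystem crossing forms the second C–C bond. The closest known reaction type is the triplet-sensitised [2+2] photocycloaddition of maleic anhydride and cyclic enones with alkynes, which is known for this very pair. The four-membered ring closes by radical–radical recombination of the 1,4-biradical, a stepwise formal [2+2] rather than a concerted process. The two new stereocentres, C1 and C5 of 3 (the future C3 and C4 of the oxolane), are controlled by ring strain alone: a trans fusion between the five-membered anhydride and a cyclobutene is not attainable, so the hydrogens end cis and 3 is meso. The step needs chemoselectivity, namely cross-addition in preference to photodimerisation of 1 and to a second addition of triplet 1 to the strained double bond of 3; a solution kept saturated with 2 at low temperature, interruption before 1 is fully consumed, and the absence in 3 of any chromophore absorbing above 300 nm should secure this. No regiochemical or facial question arises because both partners are symmetrical. For safety 2 is used only at atmospheric pressure, from a cold-trap-purified stream in copper-free lines, preferably in a flow photoreactor with a small irradiated volume.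

Step 2
Reactants: 4 4-bromo-2,6-dimethoxyphenol
Product: 5 2-(benzyloxy)-5-bromo-1,3-dimethoxybenzene
Conditions: BnBr, K2CO3, DMF, 60 °C
Reagents that add atoms: benzyl bromide, BrCc1ccccc1
Why: Williamson ether synthesis: the phenoxide of 4 displaces bromide from the benzylic halide on oxygen; the benzyl ether should then tolerate magnesium, organolithium, silane/acid and ozone. No stereocentre is involved.

Step 3
Reactants: 5 2-(benzyloxy)-5-bromo-1,3-dimethoxybenzene; 3 cis-3-oxabicyclo[3.2.0]hept-6-ene-2,4-dione
Product: 7 cis-2-[4-(benzyloxy)-3,5-dimethoxybenzoyl]cyclobut-3-ene-1-carboxylic acid (racemic; in equilibrium with its ring-closed hydroxy-lactone tautomer), via arylmagnesium bromide 6 (not isolated)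
Conditions: Mg, I2 (cat.), THF, reflux then rt; added to 3, THF, −78 → −20 °C; 1 M HCl
Reagents that add atoms: none
Why: Magnesium insertion gives 6, which opens the cyclic anhydride by nucleophilic acyl substitution (Grignard addition to an anhydride); at −78 °C with inverse addition the bromomagnesium carboxylate should resist a second addition. Both carbonyl groups of meso 3 are equivalent, so one racemic keto acid forms; the cis relationship survives because no bond to a ring stereocentre is broken and enolisation towards an alkylidenecyclobutene is strained.

Step 4
Reactants: 7 cis-2-[4-(benzyloxy)-3,5-dimethoxybenzoyl]cyclobut-3-ene-1-carboxylic acid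
Product: 8 4-endo-[4-(benzyloxy)-3,5-dimethoxyphenyl]-3-oxabicyclo[3.2.0]hept-6-en-2-one (cis-fused; aryl on the same face of the lactone ring as C6 and C7; racemic)
Conditions: Et3SiH (2 equiv), TFA, CH2Cl2, −20 → 0 °C
Reagents that add atoms: none
Why: Ionic hydrogenation of a γ-keto acid: in acid 7 closes to its hydroxy-lactone tautomer, which ionises to an aryl-stabilised acyloxycarbenium ion held in the cis-fused bicycle. Et3SiH should deliver hydride to the convex face, anti to the cyclobutene carbon on the adjacent ring-fusion atom, so the new benzylic stereocentre carries its aryl group endo, cis to the future CH2OH carbons. Low temperature and a small excess of silane are chosen so that the benzylic C–O bond of 8 does not ionise a second time.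

Step 5
Reactants: 5 2-(benzyloxy)-5-bromo-1,3-dimethoxybenzene; 8 4-endo-[4-(benzyloxy)-3,5-dimethoxyphenyl]-3-oxabicyclo[3.2.0]hept-6-en-2-one
Product: 10 2,4-bis[4-(benzyloxy)-3,5-dimethoxyphenyl]-3-oxabicyclo[3.2.0]hept-6-en-2-ol (cis-fused; 4-aryl endo; hemiketal carbon as an anomer mixture in equilibrium with the open hydroxy ketone; racemic), via aryllithium 9 (not isolated)
Conditions: 5, n-BuLi, THF, −78 °C; then 8, THF, −78 °C; aq. NH4Cl
Reagents that add atoms: none
Why: Bromine–lithium exchange gives 9, which adds once to the lactone carbonyl (organolithium addition to a lactone, as in C-aryl glycoside synthesis); the lithium hemiketal alkoxide is stable at −78 °C, so the reaction should stop at the lactol. Deprotonation α to the carbonyl is disfavoured because the enolate would place a double bond at the cyclobutene ring fusion; the configuration of the hemiketal carbon is irrelevant because step 6 erases it.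

Step 6
Reactants: 10 2,4-bis[4-(benzyloxy)-3,5-dimethoxyphenyl]-3-oxabicyclo[3.2.0]hept-6-en-2-ol
Product: 11 2,4-di-endo-bis[4-(benzyloxy)-3,5-dimethoxyphenyl]-3-oxabicyclo[3.2.0]hept-6-ene (cis-fused; both aryl groups cis to C6 and C7; meso)
Conditions: Et3SiH, BF3·OEt2, CH2Cl2, −78 → −40 °C; Et3N quench at −40 °C
Reagents that add atoms: none
Why: BF3·OEt2 ionises the hemiketal to an aryl-conjugated oxocarbenium ion and Et3SiH reduces it (reductive deoxygenation of a lactol). Hydride should enter from the convex face, opposite the cyclobutene and the endo aryl group at C4, so the second aryl group is also forced endo and all four substituents of the future oxolane are cis. The cold amine quench is meant to stop acid-promoted reopening of the benzylic C–O bonds of the strained product.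

Step 7
Reactants: 11 2,4-di-endo-bis[4-(benzyloxy)-3,5-dimethoxyphenyl]-3-oxabicyclo[3.2.0]hept-6-ene
Product: 14 {all-cis-2,5-bis[4-(benzyloxy)-3,5-dimethoxyphenyl]oxolane-3,4-diyl}dimethanol (meso), via methoxy-hydroperoxide aldehyde 12 (not isolated), via dialdehyde 13 (not isolated)
Conditions: O3, CH2Cl2–MeOH, Sudan Red 7B (trace), −78 °C; then NaBH4, −78 → 0 °C
Reagents that add atoms: ozone, [O-][O+]=O
Why: Ozonolysis with reductive work-up: ozone should add to the strained cis-disubstituted alkene far faster than to the trialkoxyarenes, the carbonyl oxide is trapped by methanol to give 12, and NaBH4 reduces the hydroperoxy acetal and both aldehyde groups (through 13) to the diol. The indicator dye marks the end-point before arene oxidation begins, and reduction at low temperature should outrun enolisation of 13, so the four stereocentres, none of which is touched, stay all-cis.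

Step 8
Reactants: 14 {all-cis-2,5-bis[4-(benzyloxy)-3,5-dimethoxyphenyl]oxolane-3,4-diyl}dimethanol
Product: 15 [(2R,3R,4S,5S)-2,5-bis(4-hydroxy-3,5-dimethoxyphenyl)oxolane-3,4-diyl]dimethanol (meso, all-cis; CNP0170897.3)
Conditions: H2 (1 atm), 10% Pd/C, EtOAc–MeOH, rt
Reagents that add atoms: none
Why: Hydrogenolysis of the two aryl benzyl ethers over palladium; these should cleave much faster than the benzylic C–O bonds of the oxolane, and the neutral medium avoids acid-induced epimerisation at C2 and C5. No stereocentre is formed or affected.

## Compound list

1 | maleic anhydride | O=C1C=CC(=O)O1 | starting material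
2 | acetylene | C#C | starting material
3 | cis-3-oxabicyclo[3.2.0]hept-6-ene-2,4-dione (meso) | O=C1OC(=O)[C@H]2C=C[C@@H]12 | intermediate
4 | 4-bromo-2,6-dimethoxyphenol | COc1cc(Br)cc(OC)c1O | starting material
5 | 2-(benzyloxy)-5-bromo-1,3-dimethoxybenzene | COc1cc(Br)cc(OC)c1OCc1ccccc1 | intermediate
6 | [4-(benzyloxy)-3,5-dimethoxyphenyl]magnesium bromide | COc1cc([Mg]Br)cc(OC)c1OCc1ccccc1 | intermediate (not isolated)
7 | cis-2-[4-(benzyloxy)-3,5-dimethoxybenzoyl]cyclobut-3-ene-1-carboxylic acid (racemic) | COc1cc(C(=O)[C@@H]2C=C[C@@H]2C(=O)O)cc(OC)c1OCc1ccccc1 | intermediate
8 | 4-endo-[4-(benzyloxy)-3,5-dimethoxyphenyl]-3-oxabicyclo[3.2.0]hept-6-en-2-one (cis-fused, racemic) | COc1cc([C@H]2OC(=O)[C@H]3C=C[C@@H]23)cc(OC)c1OCc1ccccc1 | intermediate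
9 | [4-(benzyloxy)-3,5-dimethoxyphenyl]lithium | COc1cc([Li])cc(OC)c1OCc1ccccc1 | intermediate (not isolated)
10 | 2,4-bis[4-(benzyloxy)-3,5-dimethoxyphenyl]-3-oxabicyclo[3.2.0]hept-6-en-2-ol (cis-fused, 4-aryl endo, anomer mixture, racemic) | COc1cc([C@H]2OC(O)(c3cc(OC)c(OCc4ccccc4)c(OC)c3)[C@H]3C=C[C@@H]23)cc(OC)c1OCc1ccccc1 | intermediate
11 | 2,4-di-endo-bis[4-(benzyloxy)-3,5-dimethoxyphenyl]-3-oxabicyclo[3.2.0]hept-6-ene (cis-fused, meso) | COc1cc([C@H]2O[C@@H](c3cc(OC)c(OCc4ccccc4)c(OC)c3)[C@H]3C=C[C@@H]23)cc(OC)c1OCc1ccccc1 | intermediate
12 | all-cis-2,5-bis[4-(benzyloxy)-3,5-dimethoxyphenyl]-4-[hydroperoxy(methoxy)methyl]oxolane-3-carbaldehyde (racemic, acetal carbon unassigned) | COc1cc([C@H]2O[C@@H](c3cc(OC)c(OCc4ccccc4)c(OC)c3)[C@@H](C(OC)OO)[C@H]2C=O)cc(OC)c1OCc1ccccc1 | intermediate (not isolated)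
13 | all-cis-2,5-bis[4-(benzyloxy)-3,5-dimethoxyphenyl]oxolane-3,4-dicarbaldehyde (meso) | COc1cc([C@H]2O[C@@H](c3cc(OC)c(OCc4ccccc4)c(OC)c3)[C@@H](C=O)[C@H]2C=O)cc(OC)c1OCc1ccccc1 | intermediate (not isolated)
14 | {all-cis-2,5-bis[4-(benzyloxy)-3,5-dimethoxyphenyl]oxolane-3,4-diyl}dimethanol (meso) | COc1cc([C@H]2O[C@@H](c3cc(OC)c(OCc4ccccc4)c(OC)c3)[C@@H](CO)[C@H]2CO)cc(OC)c1OCc1ccccc1 | intermediate
15 | [(2R,3R,4S,5S)-2,5-bis(4-hydroxy-3,5-dimethoxyphenyl)oxolane-3,4-diyl]dimethanol (meso, all-cis) | COc1cc([C@H]2O[C@@H](c3cc(OC)c(O)c(OC)c3)[C@@H](CO)[C@H]2CO)cc(OC)c1O | target

## Step count and least certain steps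

Total step count: 8. Longest linear sequence: 7 steps (steps 1, 3, 4, 5, 6, 7, 8; the branch from 4 through step 2 is equally long).

Step 1 (key step). The most likely problems are incomplete conversion with competing photodimerisation of 1, and consumption of the product by a second photocycloaddition onto its strained double bond; both follow from the fact that every alkene present can intercept triplet 1. Handling a gaseous alkyne under irradiation also limits scale. Fallback: setting out from 1, the same sensitised [2+2] is run with liquid (E)-1,2-dichloroethene in excess as an alkyne surrogate to give 6,7-dichloro-3-oxabicyclo[3.2.0]heptane-2,4-dione F1. Reductive 1,2-elimination of the two chlorines with activated zinc (Zn, Ac2O, toluene, 85 °C) then returns to the route at 3. The same two C–C bonds are formed.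

Step 4. The most likely problems are a second ionisation of the benzylic lactone C–O bond, leading to over-reduction by benzylic C–O hydrogenolysis or to equilibration towards the less crowded exo-aryl epimer, and ring expansion of the cyclobutenylcarbinyl cation. The cause is that an acyloxy-substituted cation is less stabilised than an alkoxy-substituted one and that the product still holds an ionisable bond. Fallback: setting out from 7, NaBH4 (aq. NaOH–MeOH, 0 °C) reduces the ketone without any cation to cis-2-{[4-(benzyloxy)-3,5-dimethoxyphenyl](hydroxy)methyl}cyclobut-3-ene-1-carboxylic acid F2, expected as two carbinol epimers. The epimer whose hydroxyl group is configured as in 8 lactonises with retention on mild acidification. The other is closed with inversion under Mitsunobu conditions (PPh3, DIAD, THF, 0 °C). Both converge on 8.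

Step 7. The most likely problems are loss of chemoselectivity as the alkene runs out (ozone attack on the trialkoxyarenes or on the benzylic ether CH2 groups) and base-promoted epimerisation at C3/C4 of 13 before hydride arrives. Fallback: setting out from 11, catalytic OsO4 with N-methylmorpholine N-oxide (acetone–water) dihydroxylates the cyclobutene on its exposed face to 2,4-di-endo-bis[4-(benzyloxy)-3,5-dimethoxyphenyl]-3-oxabicyclo[3.2.0]heptane-6,7-diol F3. NaIO4 (THF–pH 7 buffer) cleaves this glycol to 13, which is reduced at once with NaBH4, rejoining the route at 14. Ozone is avoided and the aldehyde is generated at neutral pH.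

Step 3. The most likely problem is double addition of the organomagnesium reagent once the first tetrahedral intermediate collapses, favoured by local warming or poor mixing. Fallback: setting out from 3, ring opening with MeNH(OMe)·HCl and pyridine (CH2Cl2, 0 °C) gives cis-2-[methoxy(methyl)carbamoyl]cyclobut-3-ene-1-carboxylic acid F4. Two equivalents of 6 are then used: the first forms the carboxylate and the second adds once to the N-methoxy-N-methylamide, whose magnesium chelate persists until work-up. This returns to the route at 7.

## Further compounds

F1 | step 1 | 6,7-dichloro-3-oxabicyclo[3.2.0]heptane-2,4-dione (cis-fused, chlorine stereoisomers unassigned) | O=C1OC(=O)[C@H]2C(Cl)C(Cl)[C@@H]12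
F2 | step 4 | cis-2-{[4-(benzyloxy)-3,5-dimethoxyphenyl](hydroxy)methyl}cyclobut-3-ene-1-carboxylic acid (racemic, both carbinol epimers) | COc1cc(C(O)[C@@H]2C=C[C@@H]2C(=O)O)cc(OC)c1OCc1ccccc1
F3 | step 7 | 2,4-di-endo-bis[4-(benzyloxy)-3,5-dimethoxyphenyl]-3-oxabicyclo[3.2.0]heptane-6,7-diol (hydroxyl groups cis to the ring-fusion hydrogens, meso) | COc1cc([C@H]2O[C@@H](c3cc(OC)c(OCc4ccccc4)c(OC)c3)[C@H]3[C@H](O)[C@H](O)[C@@H]23)cc(OC)c1OCc1ccccc1
F4 | step 3 | cis-2-[methoxy(methyl)carbamoyl]cyclobut-3-ene-1-carboxylic acid (racemic) | CON(C)C(=O)[C@@H]1C=C[C@@H]1C(=O)O
A1 | alternative 1 | dimethyl trans-2-(acetoxymethyl)-3-(4-acetoxy-3,5-dimethoxyphenyl)cyclopropane-1,1-dicarboxylate (racemic) | COC(=O)C1(C(=O)OC)[C@H](COC(C)=O)[C@H]1c1cc(OC)c(OC(C)=O)c(OC)c1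
A2 | alternative 1 | 4-(benzyloxy)-3,5-dimethoxybenzaldehyde | COc1cc(C=O)cc(OC)c1OCc1ccccc1
A3 | alternative 1 | dimethyl 2,4,5-cis-4-(acetoxymethyl)-5-(4-acetoxy-3,5-dimethoxyphenyl)-2-(4-benzyloxy-3,5-dimethoxyphenyl)tetrahydrofuran-3,3-dicarboxylate | COc1cc([C@H]2O[C@@H](c3cc(OC)c(OC(C)=O)c(OC)c3)[C@@H](COC(C)=O)C2(C(=O)OC)C(=O)OC)cc(OC)c1OCc1ccccc1
A4 | alternative 2 | cis-N,N'-di(quinolin-8-yl)tetrahydrofuran-3,4-dicarboxamide (meso) | C1OC[C@@H](C(=O)Nc2cccc3cccnc23)[C@H]1C(=O)Nc1cccc2cccnc12
A5 | alternative 2 | 2-(benzyloxy)-5-iodo-1,3-dimethoxybenzene | COc1cc(I)cc(OC)c1OCc1ccccc1
A6 | alternative 2 | all-cis-2,5-bis(4-benzyloxy-3,5-dimethoxyphenyl)-N,N'-di(quinolin-8-yl)tetrahydrofuran-3,4-dicarboxamide | COc1cc([C@H]2O[C@@H](c3cc(OC)c(OCc4ccccc4)c(OC)c3)[C@@H](C(=O)Nc3cccc4cccnc34)[C@H]2C(=O)Nc2cccc3cccnc23)cc(OC)c1OCc1ccccc1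
A7 | alternative 3 | dimethyl cis-2,6-bis(4-benzyloxy-3,5-dimethoxyphenyl)-1,4-oxathiane-3,5-dicarboxylate 4,4-dioxide (ester-bearing carbons unassigned) | COc1cc([C@@H]2O[C@H](c3cc(OC)c(OCc4ccccc4)c(OC)c3)C(C(=O)OC)S(=O)(=O)C2C(=O)OC)cc(OC)c1OCc1ccccc1
A8 | alternative 3 | dimethyl cis-2,5-bis(4-benzyloxy-3,5-dimethoxyphenyl)-2,5-dihydrofuran-3,4-dicarboxylate | COc1cc([C@@H]2O[C@H](c3cc(OC)c(OCc4ccccc4)c(OC)c3)C(C(=O)OC)=C2C(=O)OC)cc(OC)c1OCc1ccccc1
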